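**Retrosynthetic overview**
1. Target ⇒ conjugated 7-en-17-al acid. The 6-ene/8-H array comes from a stereospecific deconjugation: axial PhSeH addition at C-7, then a selenoxide syn-elimination that can only reach H-6.
2. Conjugated enal acid ⇒ ent-labda-7,13-dienoate, by allylic oxidation of C-17 and cleavage of the tert-butyl ester.
3. ent-Labdadienoate ⇒ acyclic tetraene, by one enantioselective proton-initiated cation–olefin cascade on the complete, fully oxygenated C20 chain. Ring A closes first (C-4/C-5 bond) and ring B directly after (C-9/C-10 bond), as in geranylgeranyl diphosphate → ent-copalyl cation. The electron-poor 13-ene is the built-in stop.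
4. Acyclic tetraene ⇒ acetoxymethyl ketone + stabilised ylide (E-selective Wittig). The ketone ⇒ farnesylacetone (terminal acetoxylation).

Assumption: geometrically pure (5E,9E)-farnesylacetone is bought. Positions are given in labdane numbering: decalin C-1 to C-10, side chain C-11 to C-16, C-17 on C-8, C-20 on C-10.

**Step 1**
Reactants: 1 (5E,9E)-farnesylacetone
Product: 3 (5E,9E)-6,10,14-trimethyl-2-oxopentadeca-5,9,13-trien-1-yl acetate, via silyl enol ether 2 (not isolated)
Conditions: LiN(i-Pr)2, Me3SiCl, THF, −78 °C; solvent swap; Pb(OAc)4, CH2Cl2, −20 to 0 °C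
Reagents that add atoms: chlorotrimethylsilane C[Si](C)(C)Cl (silyl group of 2 only); lead tetraacetate CC(=O)O[Pb](OC(C)=O)(OC(C)=O)OC(C)=O
Why: Kinetic deprotonation on the CH3 side and O-silylation give the terminal silyl enol ether, the most electron-rich alkene present, which Pb(OAc)4 acetoxylates (Rubottom-type oxidation) before the three trisubstituted alkenes react; no stereocentre is formed.

**Step 2**
Reactants: 3 acetoxymethyl ketone; 4 tert-butyl (triphenylphosphoranylidene)acetate
Product: 5 tert-butyl (2E,6E,10E)-3-(acetoxymethyl)-7,11,15-trimethylhexadeca-2,6,10,14-tetraenoate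
Conditions: PhCO2H (10 mol %), toluene, 100 °C
Reagents that add atoms: tert-butyl (triphenylphosphoranylidene)acetate (compound 4) CC(C)(C)OC(=O)C=P(c1ccccc1)(c1ccccc1)c1ccccc1
Why: The neutral Wittig olefination with a stabilised ylide tolerates the base-sensitive acyloxy ketone, and α-oxygenated ketones place the ester trans to the CH2O arm, so the 2E alkene (chain cis to the ester) is the main product and the minor 2Z isomer is removed by chromatography.

**Step 3 (key step)**
Reactants: 5 acyclic tetraene ester
Product: 6 tert-butyl (E)-3-(acetoxymethyl)-5-[(1R,4aR,8aR)-2,5,5,8a-tetramethyl-1,4,4a,5,6,7,8,8a-octahydronaphthalen-1-yl]pent-2-enoate (ent-labda-7,13-diene; 5R,9R,10R)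
Conditions: SnCl4 (3.0 equiv), (S)-2'-[(2-fluorobenzyl)oxy]-1,1'-binaphthalen-2-ol (3.3 equiv, recovered), toluene, −78 °C, 72 h; aq NaHCO3
Reagents that add atoms: none
Why: Proposed new method: the SnCl4-activated chiral binaphthol proton adds to one face of the terminal isopropylidene alkene and the all-E triene folds chair–chair, so that two anti additions (Stork–Eschenmoser) set C-5, C-10 and C-9 together as the trans-decalin with an equatorial C-9 chain, the (S)-ligand being chosen because its (R)-antipode gives the normal ambrox-type series, while the 13-ene, deactivated by the ester, the acetoxymethyl group and bound SnCl4, cannot attack the C-8 cation, which therefore loses axial H-7 to give the 7-ene; the closest known reaction type is the Lewis-acid-assisted chiral Brønsted acid cyclisation of homofarnesyl ethers and homopolyprenylarenes, which so far relies on an internal oxygen or aryl terminator rather than on proton loss.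

**Step 4**
Reactants: 6 ent-labda-7,13-dienoate
Product: 7 tert-butyl (E)-3-(acetoxymethyl)-5-[(1S,4aR,8aR)-2-formyl-5,5,8a-trimethyl-1,4,4a,5,6,7,8,8a-octahydronaphthalen-1-yl]pent-2-enoate
Conditions: SeO2 (2 equiv), 1,4-dioxane, trace H2O, 90 °C
Reagents that add atoms: selenium dioxide O=[Se]=O
Why: In the Riley allylic oxidation (ene reaction, then 2,3-sigmatropic shift) selenium attacks the less substituted C-7 and oxygen goes to the only unhindered allylic carbon on the C-8 terminus, the C-17 methyl, hot dioxane carries the alcohol on to the enal, and the electron-poor 13-ene, the acetate, the ester and all stereocentres are untouched.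

**Step 5**
Reactants: 7 enal tert-butyl ester
Product: 8 (E)-3-(acetoxymethyl)-5-[(1S,4aR,8aR)-2-formyl-5,5,8a-trimethyl-1,4,4a,5,6,7,8,8a-octahydronaphthalen-1-yl]pent-2-enoic acid
Conditions: CF3CO2H/CH2Cl2 (1:4), 0 to 20 °C
Reagents that add atoms: none
Why: Acidolysis of the tert-butyl ester (E1 loss of the tert-butyl group) spares the primary acetate and the deactivated enal alkene, and it is placed here because the final β,γ-unsaturated aldehyde would not tolerate acid; crystalline 8 is also the point at which enantiomeric purity is raised by recrystallisation.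

**Step 6**
Reactants: 8 enal acid
Product: 11 (E)-3-(acetoxymethyl)-5-[(1R,2S,4aR,8aS)-2-formyl-5,5,8a-trimethyl-1,2,4a,5,6,7,8,8a-octahydronaphthalen-1-yl]pent-2-enoic acid, via selenide 9 (not isolated), via selenoxide 10 (not isolated)
Conditions: PhSeH (1.0 equiv), Et3N (0.1 equiv), CH2Cl2, −20 °C, dark; then mCPBA (1.05 equiv), −78 °C; pyridine (3 equiv), −78 to 20 °C
Reagents that add atoms: benzeneselenol [SeH]c1ccccc1 (in 9 and 10 only); mCPBA OOC(=O)c1cccc(Cl)c1 (oxygen of 10 only)
Why: Selenol Michael addition followed by selenoxide syn-elimination: PhSe adds axially to C-7 on the face opposite the C-10 methyl and the enol is protonated anti to selenium, which sets C-8 with an axial H and an equatorial formyl group trans to the C-9 chain (also the more stable epimer), so that in 10 the only hydrogen cis to selenium sits on C-6 and the elimination can only give the 6-ene without touching C-8, any unreacted 8 being inert and recyclable.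

**Compound list**
1 | (5E,9E)-6,10,14-trimethylpentadeca-5,9,13-trien-2-one (farnesylacetone) | CC(C)=CCC/C(C)=C/CC/C(C)=C/CCC(C)=O | starting material
2 | trimethyl{[(5E,9E)-6,10,14-trimethylpentadeca-1,5,9,13-tetraen-2-yl]oxy}silane | CC(C)=CCC/C(C)=C/CC/C(C)=C/CCC(=C)O[Si](C)(C)C | intermediate
3 | (5E,9E)-6,10,14-trimethyl-2-oxopentadeca-5,9,13-trien-1-yl acetate | CC(C)=CCC/C(C)=C/CC/C(C)=C/CCC(=O)COC(C)=O | intermediate
4 | tert-butyl (triphenylphosphoranylidene)acetate | CC(C)(C)OC(=O)C=P(c1ccccc1)(c1ccccc1)c1ccccc1 | starting material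
5 | tert-butyl (2E,6E,10E)-3-(acetoxymethyl)-7,11,15-trimethylhexadeca-2,6,10,14-tetraenoate | CC(C)=CCC/C(C)=C/CC/C(C)=C/CC/C(COC(C)=O)=C\C(=O)OC(C)(C)C | intermediate
6 | tert-butyl ent-16-acetoxylabda-7,13E-dien-15-oate (5R,9R,10R) | CC(=O)OC/C(=C/C(=O)OC(C)(C)C)CC[C@@H]1C(C)=CC[C@@H]2C(C)(C)CCC[C@@]12C | intermediate
7 | tert-butyl ent-16-acetoxy-17-oxolabda-7,13E-dien-15-oate | CC(=O)OC/C(=C/C(=O)OC(C)(C)C)CC[C@@H]1C(C=O)=CC[C@@H]2C(C)(C)CCC[C@@]12C | intermediate
8 | ent-16-acetoxy-17-oxolabda-7,13E-dien-15-oic acid | CC(=O)OC/C(=C/C(=O)O)CC[C@@H]1C(C=O)=CC[C@@H]2C(C)(C)CCC[C@@]12C | intermediate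
9 | (E)-3-(acetoxymethyl)-5-[(1R,2S,3S,4aR,8aS)-2-formyl-5,5,8a-trimethyl-3-(phenylselanyl)decahydronaphthalen-1-yl]pent-2-enoic acid (axial 7-SePh anti to C-20, equatorial 8-CHO) | CC(=O)OC/C(=C/C(=O)O)CC[C@@H]1[C@@H](C=O)[C@@H]([Se]c3ccccc3)C[C@@H]2C(C)(C)CCC[C@@]12C | intermediate
10 | selenoxide of 9 (either configuration at Se) | CC(=O)OC/C(=C/C(=O)O)CC[C@@H]1[C@@H](C=O)[C@@H]([Se](=O)c3ccccc3)C[C@@H]2C(C)(C)CCC[C@@]12C | intermediate
11 | ent-16-acetoxy-17-oxolabda-6,13E-dien-15-oic acid (5R,8S,9R,10S), CNP0217581.1 | CC(=O)OC/C(=C/C(=O)O)CC[C@@H]1[C@@H](C=O)C=C[C@@H]2C(C)(C)CCC[C@@]12C | target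

**Total step count:** 6. **Longest linear sequence:** 6 (1 → 11).

**Steps most likely to fail**

Step 3. The two ester groups may tie up SnCl4. The cascade may stop after ring A. Proton loss may give 7-ene/8(17)-ene mixtures, and the ee may stay below 90 %.

The fallback sets out from 5 and comes back at 6, and it splits the cascade into two ring closures. Compound 5 is treated with the same chiral SnCl4–binaphthol acid only until ring A has closed. This gives tert-butyl (2E,6E)-3-(acetoxymethyl)-7-methyl-9-[(1R)-2,6,6-trimethylcyclohex-2-en-1-yl]nona-2,6-dienoate F1, which is isolated and whose C-5 centre already carries the enantioselection. Its ring alkene is then re-ionised with the achiral acid CF3CO2H·SnCl4 in 2-nitropropane at −78 °C. Ring B closes through a chair transition state under substrate control by C-5 and gives 6.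

Step 4. SeO2 may over-oxidise, attack C-6 or C-9, or leave colloidal selenium that is hard to remove.

The fallback sets out from 6 and comes back at 7, and it replaces the selenium ene/sigmatropic route by electrophilic chlorination and N-oxide oxidation. HOCl (Ca(OCl)2, solid CO2, CH2Cl2/H2O, 0 °C) attacks the 7-ene from the face opposite C-20, and a C-17 proton is lost. This gives the axial 7-chloro-8(17)-ene tert-butyl ester F2. N-methylmorpholine N-oxide in MeCN at 60 °C displaces the aligned axial chloride in an SN2′ sense at C-17 and gives the N-alkoxy-N-methylmorpholinium chloride F3. Excess N-oxide then collapses this salt to enal 7.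

Step 6. In 10, H-8 is anti-periplanar to the C–Se bond and is acidified by the formyl group. An anti elimination (E1cB) back to 8 may therefore outrun the syn-elimination. The liberated selenenic acid may also attack the new alkene.

The fallback sets out from 8 and comes back at 11, and it removes the acidity before selenium is expelled.
- The selenol addition is run as above to 9. NaBH4 in MeOH is then added at −20 °C instead of the peracid, which gives the 7-phenylselanyl-17-ol acid F4.
- mCPBA at −78 °C converts it into the corresponding selenoxide alcohol F5.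
- On warming, F5 can again lose only H-6 and gives the 6-en-17-ol acid F6, with C-8 intact.
- Dess–Martin periodinane with NaHCO3 in CH2Cl2 at 0 °C oxidises this homoallylic alcohol to 11 without moving the double bond.

**Further compounds**
F1 | step 3 | tert-butyl (2E,6E)-3-(acetoxymethyl)-7-methyl-9-[(1R)-2,6,6-trimethylcyclohex-2-en-1-yl]nona-2,6-dienoate | CC(=O)OC/C(=C/C(=O)OC(C)(C)C)CC/C=C(\C)CC[C@H]1C(C)=CCCC1(C)C
F2 | step 4 | tert-butyl ent-16-acetoxy-7-chlorolabda-8(17),13E-dien-15-oate (axial chloride anti to C-20) | CC(=O)OC/C(=C/C(=O)OC(C)(C)C)CC[C@@H]1C(=C)[C@@H](Cl)C[C@@H]2C(C)(C)CCC[C@@]12C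
F3 | step 4 | N-methyl-N-[(ent-16-acetoxy-15-tert-butoxy-15-oxolabda-7,13E-dien-17-yl)oxy]morpholinium chloride | CC(=O)OC/C(=C/C(=O)OC(C)(C)C)CC[C@@H]1C(CO[N+]3(C)CCOCC3)=CC[C@@H]2C(C)(C)CCC[C@@]12C.[Cl-]
F4 | step 6 | 17-alcohol of 9 (7-phenylselanyl-17-ol acid) | CC(=O)OC/C(=C/C(=O)O)CC[C@@H]1[C@@H](CO)[C@@H]([Se]c3ccccc3)C[C@@H]2C(C)(C)CCC[C@@]12C
F5 | step 6 | selenoxide of F4 | CC(=O)OC/C(=C/C(=O)O)CC[C@@H]1[C@@H](CO)[C@@H]([Se](=O)c3ccccc3)C[C@@H]2C(C)(C)CCC[C@@]12C
F6 | step 6 | ent-16-acetoxy-17-hydroxylabda-6,13E-dien-15-oic acid | CC(=O)OC/C(=C/C(=O)O)CC[C@@H]1[C@@H](CO)C=C[C@@H]2C(C)(C)CCC[C@@]12C
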